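**Assumption:** abietane/podocarpane numbering and α/β descriptors (C10 methyl = β) are used for the tricyclic compounds. The route is designed on paper and has not been run; the auxiliary sense in step 4 is assigned by analogy with the 2-methylcyclohexanone case.

## Retrosynthetic overview

1. The target is a C2-symmetric head-to-tail dimer; cutting both C7–O bonds gives two molecules of the 6α-silyloxy-7-ketone 23, joined by reductive etherification (central 1,4-dioxane formed last).
2. 23 comes from sugiol methyl ether 20 (Rubottom oxidation), 20 from ferruginol methyl ether 19 (benzylic oxidation), and 19 from 12-methoxypodocarpatriene 16 (acylation, MeMgBr, ionic hydrogenation for the isopropyl group).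
3. 16 comes from enone 12 (reductive methylation, Wolff–Kishner); 12 comes from diketone 10 by aldol condensation, which closes ring A.
4. Key C–C bond: C10–C1, by asymmetric Michael addition of the (R)-1-phenylethylamine enamine of 2-tetralone 5 to ethyl vinyl ketone 8; this sets the quaternary centre.
5. Ring order: ring C (bought) and ring B (from tetralone 1), then ring A (Robinson annulation), then the dioxane.

## Route

Step 1
Reactants: 1 7-methoxy-1-tetralone
Product: 3 6-methoxy-4-methyl-1,2-dihydronaphthalene, via tertiary alcohol 2 (not isolated)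
Conditions: MeMgBr, THF, 0 °C to rt; aq. NH4Cl; then TsOH (cat.), toluene, 80 °C
Reagents that add atoms: methylmagnesium bromide, C[Mg]Br
Why: Grignard 1,2-addition to the aryl ketone followed by acid-catalysed (E1) dehydration of the tertiary benzylic alcohol gives the conjugated alkene; no stereocentre remains.

Step 2
Reactants: 3 6-methoxy-4-methyl-1,2-dihydronaphthalene
Product: 5 7-methoxy-1-methyl-2-tetralone (racemic), via epoxide 4 (not isolated)
Conditions: mCPBA, NaHCO3, CH2Cl2, 0 °C; then TsOH (cat.), toluene, rt
Reagents that add atoms: mCPBA, O=C(OO)c1cccc(Cl)c1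
Why: Prilezhaev epoxidation then Meinwald rearrangement (tertiary benzylic cation, 1,2-hydride shift) gives the 2-tetralone; C1 is racemic and enolisable, which the next two steps exploit.

Step 3
Reactants: 5 7-methoxy-1-methyl-2-tetralone; 6 (R)-1-phenylethylamine
Product: 7 7-methoxy-1-methyl-N-[(1R)-1-phenylethyl]-3,4-dihydronaphthalen-2-amine (secondary enamine tautomer of the imine)
Conditions: toluene, TsOH (cat.), Dean–Stark, reflux, Ar
Reagents that add atoms: none
Why: Ketone–amine condensation with azeotropic water removal gives the imine, which rests as the aryl-conjugated secondary enamine; the C1 centre is erased and the auxiliary centre is untouched.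

Step 4
Reactants: 7 chiral enamine; 8 ethyl vinyl ketone (pent-1-en-3-one)
Product: 10 (1R)-7-methoxy-1-methyl-1-(3-oxopentyl)-3,4-dihydronaphthalen-2(1H)-one, via Michael-adduct imine 9 (not isolated)
Conditions: 8 (1.5 equiv), THF, 40 °C, 3 d; then 20% aq. AcOH, rt
Reagents that add atoms: water, O
Why: d'Angelo asymmetric Michael addition: the enamine adds to the enone through a compact aza-ene-like transition state with internal N–H transfer, on the face anti to the auxiliary phenyl, so the (R)-amine gives the (R) quaternary centre (the future C10 with β-methyl, about 90% ee expected); hydrolysis releases the diketone and the amine.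

Step 5
Reactants: 10 diketone
Product: 12 (4aS)-6-methoxy-1,4a-dimethyl-4,4a,9,10-tetrahydrophenanthren-2(3H)-one, via ketol 11 (not isolated)
Conditions: NaOMe, MeOH, rt to 60 °C; recrystallise to ≥99% ee
Reagents that add atoms: none
Why: Intramolecular aldol condensation (second half of a Robinson annulation) closes ring A, irreversible dehydration draining any bridged ketol back through retro-aldol; the quaternary centre is not enolisable and is kept.

Step 6
Reactants: 12 enone
Product: 14 (4aS,10aR)-6-methoxy-1,1,4a-trimethyl-3,4,4a,9,10,10a-hexahydrophenanthren-2(1H)-one (12-methoxypodocarpa-8,11,13-trien-3-one), via lithium enolate 13 (not isolated)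
Conditions: Li (2.2 equiv), t-BuOH (1 equiv), NH3(l)/THF, −78 °C; isoprene; then MeI (excess), −78 to −33 °C
Reagents that add atoms: iodomethane, CI
Why: Stork reductive alkylation: dissolving-metal reduction protonates C5 axially from the α face to give the trans A/B fusion (5α-H), and the regiodefined enolate is C-methylated at C4 to form the gem-dimethyl group; without excess proton source the anisole ring is not reduced.

Step 7
Reactants: 14 ketone
Product: 16 (4bS,8aS)-3-methoxy-4b,8,8-trimethyl-4b,5,6,7,8,8a,9,10-octahydrophenanthrene (12-methoxypodocarpa-8,11,13-triene), via hydrazone 15 (not isolated)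
Conditions: N2H4·H2O, KOH, diethylene glycol, 140 °C then 210 °C
Reagents that add atoms: none
Why: Wolff–Kishner reduction (Huang–Minlon) removes the C3 carbonyl via the hydrazone and loss of N2; no stereocentre is involved.

Step 8
Reactants: 16 12-methoxypodocarpa-8,11,13-triene
Product: 17 13-acetyl-12-methoxypodocarpa-8,11,13-triene
Conditions: AcCl, AlCl3, CH2Cl2, 0 °C
Reagents that add atoms: acetyl chloride, CC(=O)Cl
Why: Friedel–Crafts acylation ortho to the methoxy group goes to C13 because C11 is blocked by the C1 methylene and C10 methyl; 0 °C avoids aryl ether cleavage.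

Step 9
Reactants: 17 aryl methyl ketone
Product: 18 2-(12-methoxypodocarpa-8,11,13-trien-13-yl)propan-2-ol
Conditions: MeMgBr, THF, 0 °C to rt
Reagents that add atoms: methylmagnesium bromide, C[Mg]Br
Why: Grignard addition to the aryl methyl ketone gives the tertiary benzylic alcohol; no new stereocentre.

Step 10
Reactants: 18 tertiary benzylic alcohol
Product: 19 12-methoxyabieta-8,11,13-triene ((+)-ferruginol methyl ether)
Conditions: Et3SiH, TFA, CH2Cl2, 0 °C to rt
Reagents that add atoms: none
Why: Ionic hydrogenation: the tertiary benzylic cation, stabilised by the ortho methoxy group, is trapped by hydride from the silane to give the isopropyl group.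

Step 11
Reactants: 19 ferruginol methyl ether
Product: 20 12-methoxyabieta-8,11,13-trien-7-one (sugiol methyl ether)
Conditions: CrO3, AcOH/H2O, rt
Reagents that add atoms: chromium trioxide, O=[Cr](=O)=O
Why: Benzylic oxidation by CrO3 at the C7 methylene, which is para to the methoxy group and so the most activated benzylic position; the hindered isopropyl methine reacts more slowly.

Step 12
Reactants: 20 sugiol methyl ether
Product: 21 12-methoxy-7-(triethylsilyloxy)abieta-6,8,11,13-tetraene
Conditions: TESOTf, Et3N, CH2Cl2, 0 °C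
Reagents that add atoms: triethylsilyl triflate, CC[Si](CC)(CC)OS(=O)(=O)C(F)(F)F
Why: Soft enolisation/O-silylation of the aryl ketone; C6 is the only enolisable position and C5 is not affected.

Step 13
Reactants: 21 silyl enol ether
Product: 23 (6R)-12-methoxy-6α-(triethylsilyloxy)abieta-8,11,13-trien-7-one, via silyloxy epoxide 22 (not isolated)
Conditions: DMDO, acetone/CH2Cl2, −40 to 0 °C
Reagents that add atoms: dimethyldioxirane, CC1(C)OO1
Why: Rubottom oxidation: the enol ether is epoxidised from the α face because the β face at C6 is shielded by the syn-axial C10 and 4β methyls, and the silyloxy epoxide opens with silyl migration to the 6α-(equatorial)-silyloxy ketone.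

Step 14
Reactants: 23 6α-silyloxy-7-ketone (two molecules)
Product: 25 target CNP0327150.1, via open-chain mono-ether 24 (not isolated)
Conditions: TMSOTf (0.5 equiv), CH2Cl2 (0.5 M), −78 °C; then Et3SiH (4 equiv), −78 to −30 °C; Et3N quench
Reagents that add atoms: none
Why: Lewis acid/silane reductive etherification run in a head-to-tail homodimerising mode: the activated C7 ketone of one molecule is attacked by the C6 silyl ether oxygen of the other and the aryl-stabilised oxocarbenium is reduced by Et3SiH from the α face (axial, anti to the axial 6β-H) to give 7β-O, then the same event repeats intramolecularly to close the dioxane, C6 staying 6α throughout.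

## Compound list

1 | 7-methoxy-3,4-dihydronaphthalen-1(2H)-one (7-methoxy-1-tetralone) | COc1ccc2c(c1)C(=O)CCC2 | starting material
2 | 7-methoxy-1-methyl-1,2,3,4-tetrahydronaphthalen-1-ol (racemic) | COc1ccc2c(c1)C(C)(O)CCC2 | intermediate
3 | 6-methoxy-4-methyl-1,2-dihydronaphthalene | COc1ccc2c(c1)C(C)=CCC2 | intermediate
4 | 6-methoxy-7b-methyl-1a,2,3,7b-tetrahydronaphtho[1,2-b]oxirene (racemic epoxide of 3) | COc1ccc2c(c1)C1(C)OC1CC2 | intermediate
5 | 7-methoxy-1-methyl-3,4-dihydronaphthalen-2(1H)-one (racemic) | COc1ccc2c(c1)C(C)C(=O)CC2 | intermediate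
6 | (R)-1-phenylethylamine | C[C@@H](N)c1ccccc1 | starting material
7 | 7-methoxy-1-methyl-N-[(1R)-1-phenylethyl]-3,4-dihydronaphthalen-2-amine (enamine tautomer of the imine) | COc1ccc2c(c1)C(C)=C(N[C@H](C)c1ccccc1)CC2 | intermediate
8 | pent-1-en-3-one (ethyl vinyl ketone) | C=CC(=O)CC | starting material
9 | N-[(1R)-1-phenylethyl] imine of (1R)-7-methoxy-1-methyl-1-(3-oxopentyl)-2-tetralone (C=N geometry undefined) | COc1ccc2c(c1)[C@@](C)(CCC(=O)CC)C(=N[C@H](C)c1ccccc1)CC2 | intermediate
10 | (1R)-7-methoxy-1-methyl-1-(3-oxopentyl)-3,4-dihydronaphthalen-2(1H)-one | COc1ccc2c(c1)[C@@](C)(CCC(=O)CC)C(=O)CC2 | intermediate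
11 | 10a-hydroxy-6-methoxy-1,4a-dimethyl-3,4,4a,9,10,10a-hexahydrophenanthren-2(1H)-one (ketol; 4a-methyl as in 12, the two new centres are a mixture) | COc1cc2c(cc1)CCC1(O)C(C)C(=O)CC[C@]21C | intermediate
12 | (4aS)-6-methoxy-1,4a-dimethyl-4,4a,9,10-tetrahydrophenanthren-2(3H)-one | COc1cc2c(cc1)CCC1=C(C)C(=O)CC[C@]21C | intermediate
13 | lithium enolate of (4aS,10aS)-6-methoxy-1,4a-dimethyl-3,4,4a,9,10,10a-hexahydrophenanthren-2(1H)-one (trans-fused, 5α-H) | COc1cc2c(cc1)CC[C@H]1C(C)=C(O[Li])CC[C@]21C | intermediate
14 | (4aS,10aR)-6-methoxy-1,1,4a-trimethyl-3,4,4a,9,10,10a-hexahydrophenanthren-2(1H)-one (12-methoxypodocarpa-8,11,13-trien-3-one) | COc1cc2c(cc1)CC[C@H]1C(C)(C)C(=O)CC[C@]21C | intermediate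
15 | hydrazone of 14 | COc1cc2c(cc1)CC[C@H]1C(C)(C)C(=NN)CC[C@]21C | intermediate
16 | (4bS,8aS)-3-methoxy-4b,8,8-trimethyl-4b,5,6,7,8,8a,9,10-octahydrophenanthrene (12-methoxypodocarpa-8,11,13-triene) | COc1cc2c(cc1)CC[C@H]1C(C)(C)CCC[C@]21C | intermediate
17 | 13-acetyl-12-methoxypodocarpa-8,11,13-triene (5α-H, 10β-Me) | COc1cc2c(cc1C(C)=O)CC[C@H]1C(C)(C)CCC[C@]21C | intermediate
18 | 2-(12-methoxypodocarpa-8,11,13-trien-13-yl)propan-2-ol (5α-H, 10β-Me) | COc1cc2c(cc1C(C)(C)O)CC[C@H]1C(C)(C)CCC[C@]21C | intermediate
19 | (5S,10S)-12-methoxyabieta-8,11,13-triene (ferruginol methyl ether) | COc1cc2c(cc1C(C)C)CC[C@H]1C(C)(C)CCC[C@]21C | intermediate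
20 | (5S,10S)-12-methoxyabieta-8,11,13-trien-7-one (sugiol methyl ether) | COc1cc2c(cc1C(C)C)C(=O)C[C@H]1C(C)(C)CCC[C@]21C | intermediate
21 | (5S,10S)-12-methoxy-7-(triethylsilyloxy)abieta-6,8,11,13-tetraene | COc1cc2c(cc1C(C)C)C(O[Si](CC)(CC)CC)=C[C@H]1C(C)(C)CCC[C@]21C | intermediate
22 | 6α,7α-epoxy-12-methoxy-7β-(triethylsilyloxy)abieta-8,11,13-triene | COc1cc2c(cc1C(C)C)[C@]1(O[Si](CC)(CC)CC)O[C@@H]1[C@H]1C(C)(C)CCC[C@]21C | intermediate
23 | (5S,6R,10S)-12-methoxy-6α-(triethylsilyloxy)abieta-8,11,13-trien-7-one | COc1cc2c(cc1C(C)C)C(=O)[C@H](O[Si](CC)(CC)CC)[C@H]1C(C)(C)CCC[C@]21C | intermediate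
24 | open-chain mono-ether: 12-methoxy-6α-[(12-methoxy-6α-triethylsilyloxyabieta-8,11,13-trien-7β-yl)oxy]abieta-8,11,13-trien-7-one | COc1cc2c(cc1C(C)C)[C@@H](O[C@H]3C(=O)c4cc(C(C)C)c(OC)cc4[C@@]4(C)CCCC(C)(C)[C@H]34)[C@H](O[Si](CC)(CC)CC)[C@H]1C(C)(C)CCC[C@]21C | intermediate
25 | CNP0327150.1: C2-symmetric dimer of two (5S,10S)-12-methoxyabieta-8,11,13-triene units joined by oxygen bridges C7–O–C6′ and C6–O–C7′ (6R,7R,6′R,7′R; 6α-O and 7β-O in each half) | COc1cc2c(cc1C(C)C)[C@H]1O[C@H]3[C@H](O[C@@H]1[C@H]1C(C)(C)CCC[C@]21C)c1cc(C(C)C)c(OC)cc1[C@@]1(C)CCCC(C)(C)[C@H]31 | target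

## Step count and risks

Total step count: 14. Longest linear sequence: 14 (the last step joins two molecules of the same intermediate).

**Step 14 (reductive cyclodimerisation) is the most likely to fail.** The first C–O bond is intermolecular between two hindered partners and competes with plain reduction of the ketone. The product's p-methoxybenzylic ethers ionise if the mixture warms. The homochiral trans,trans product must hold its central dioxane in a twist form, so equilibration at C7 through a cation would drift to a cis-fused isomer; this is why C7 is set by hydride delivery and the reaction is quenched cold.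
Fallback: leave the route at 20 and build the dioxane by epoxide chemistry instead of ketone chemistry. NaBH4 reduction of 20 gives 12-methoxyabieta-8,11,13-trien-7β-ol F1. Dehydration with TsOH in toluene gives 12-methoxyabieta-6,8,11,13-tetraene F2. α-Face epoxidation with DMDO gives 6α,7α-epoxy-12-methoxyabieta-8,11,13-triene F3. F3 is then cyclodimerised head-to-tail (BF3·OEt2 5 mol %, CH2Cl2, −78 °C, concentrated), each epoxide oxygen opening the other epoxide at benzylic C7 with inversion (7α-O to 7β-O) while C6 keeps its α oxygen. This comes back to the route at 25. Its own weakness is the competing 1,2-hydride shift to the 6-ketone.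

**Step 6 (reductive methylation)** can give Birch over-reduction of the anisole ring, proton exchange of the enolate (unmethylated or over-methylated ketone) and some O-methylation.
Fallback: set out from 12 and separate the two events. Deconjugative methylation with KOt-Bu and MeI in t-BuOH gives (4aR)-6-methoxy-1,1,4a-trimethyl-3,4,4a,9-tetrahydrophenanthren-2(1H)-one F4 (double bond moved to C5–C6). Hydrogenation over Pd/C in EtOAc then adds hydrogen from the α face, the β face being blocked by the C10 and 4β methyls, to give the trans-fused ketone. This comes back to the route at 14.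

**Step 7 (Wolff–Kishner)** involves a ketone flanked by the gem-dimethyl group, so hydrazone formation is slow and the 200 °C base can partly cleave the aryl methyl ether.
Fallback: set out from 14 and remove the oxygen through sulfur. Ethane-1,2-dithiol with BF3·OEt2 in CH2Cl2 gives the 3,3-(ethylenedithio) derivative of 12-methoxypodocarpa-8,11,13-triene F5. Desulfurisation with Raney Ni in refluxing EtOH comes back to the route at 16.

## Further compounds

F1 | step 14 | (5S,7S,10S)-12-methoxyabieta-8,11,13-trien-7β-ol (minor 7α epimer is carried along) | COc1cc2c(cc1C(C)C)[C@@H](O)C[C@H]1C(C)(C)CCC[C@]21C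
F2 | step 14 | (5S,10S)-12-methoxyabieta-6,8,11,13-tetraene | COc1cc2c(cc1C(C)C)C=C[C@H]1C(C)(C)CCC[C@]21C
F3 | step 14 | (5S,6R,7S,10S)-6α,7α-epoxy-12-methoxyabieta-8,11,13-triene | COc1cc2c(cc1C(C)C)[C@@H]1O[C@@H]1[C@H]1C(C)(C)CCC[C@]21C
F4 | step 6 | (4aR)-6-methoxy-1,1,4a-trimethyl-3,4,4a,9-tetrahydrophenanthren-2(1H)-one (10β-methyl, C5=C6 alkene) | COc1cc2c(cc1)CC=C1C(C)(C)C(=O)CC[C@]21C
F5 | step 7 | 3,3-(ethylenedithio)-12-methoxypodocarpa-8,11,13-triene (5α-H, 10β-Me) | COc1cc2c(cc1)CC[C@H]1C(C)(C)C3(SCCS3)CC[C@]21C
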